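**Retrosynthetic overview**
1. Target 29 ⇐ macrocycle 28 (desilylation) ⇐ open-chain iodide 25 by intramolecular alkyl–alkenyl Negishi coupling at C2–C3; this is the only ring-forming step and it comes last.
2. C1–C14 bond and both stereocentres ⇐ Cu-catalysed SN2 opening of (2S,3R)-2,3-epoxynerol (Sharpless) at its C2 by a primary Grignard reagent (inversion at ring C1).
3. C8–C9 ⇐ Negishi coupling of a (Z)-homoallylic zinc reagent with an (E)-alkenyl iodide; C3=C4(CH2OH)–C5 ⇐ Cu-catalysed anti-carbomagnesiation of propargyl alcohol.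
4. (Z)-C11=C12 unit with differentiated C9/C14 ends ⇐ 4-methylanisole: Birch reduction, then ozonolysis of the enol-ether bond only, opens the former arene into a Z-configured C6 chain.
5. Ring order: the aromatic six-membered ring is destroyed in steps 1–2; the 14-membered carbocycle is formed once, in step 14.

Assumption: the target is the (R,R)-isomer encoded by the SMILES; ring atoms are numbered C1 (CH bearing the side chain), C2, C3=C4 (C4 carries C15H2OH), C7=C8(Me), C11=C12(Me), C14.

**Route**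

Step 1
Reactants: 1 4-methylanisole
Product: 2 1-methoxy-4-methylcyclohexa-1,4-diene
Conditions: Li, NH3(l), t-BuOH, THF, −78 to −33 °C; NH4Cl
Reagents that add atoms: none
Why: Birch reduction protonates the ring ortho and meta to OMe, so the OMe- and Me-bearing carbons stay sp2 and the arene becomes the unconjugated 1,4-diene in which the future C11=C12 olefin is locked cis in the ring.

Step 2
Reactants: 2 1-methoxy-4-methylcyclohexa-1,4-diene
Product: 5 methyl (Z)-6-hydroxy-4-methylhex-3-enoate, via methoxy hydroperoxide 3 (not isolated), via aldehyde ester 4 (not isolated)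
Conditions: O3 (1.0 equiv), CH2Cl2/MeOH, −78 °C; Me2S; then NaBH4, 0 °C
Reagents that add atoms: ozone, [O-][O+]=O
Why: Criegee ozonolysis cleaves only the far more electron-rich enol-ether bond, giving an ester (C9) and an aldehyde (C14) while the surviving ring olefin emerges as the pure (Z)-trisubstituted alkene; NaBH4 reduces only the aldehyde.

Step 3
Reactants: 5 methyl (Z)-6-hydroxy-4-methylhex-3-enoate
Product: 6 methyl (Z)-6-bromo-4-methylhex-3-enoate
Conditions: CBr4, PPh3, CH2Cl2, 0 °C
Reagents that add atoms: carbon tetrabromide, BrC(Br)(Br)Br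
Why: Appel reaction converts the primary alcohol to the bromide by SN2 displacement of the alkoxyphosphonium ion without touching the ester or the olefin geometry.

Step 4
Reactants: 6 methyl (Z)-6-bromo-4-methylhex-3-enoate
Product: 7 (Z)-6-bromo-4-methylhex-3-en-1-ol
Conditions: i-Bu2AlH (2.2 equiv), CH2Cl2, −78 to 0 °C
Reagents that add atoms: none
Why: Hydride reduction of the ester to the primary alcohol; a primary alkyl bromide and an isolated olefin are inert to i-Bu2AlH at low temperature.

Step 5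
Reactants: 7 (Z)-6-bromo-4-methylhex-3-en-1-ol
Product: 8 (Z)-1-bromo-6-iodo-3-methylhex-3-ene
Conditions: I2, PPh3, imidazole, CH2Cl2, 0 °C
Reagents that add atoms: iodine, II
Why: Garegg–Samuelsson (Appel-type) iodination gives the primary iodide, so the two chain ends now differ as C–I (C9) and C–Br (C14).

Step 6
Reactants: 9 pent-3-yn-1-ol
Product: 10 5-bromopent-2-yne
Conditions: CBr4, PPh3, CH2Cl2, 0 °C
Reagents that add atoms: carbon tetrabromide, BrC(Br)(Br)Br
Why: Appel reaction on an unhindered primary alcohol; the internal alkyne is inert.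

Step 7
Reactants: 10 5-bromopent-2-yne; 11 prop-2-yn-1-ol
Product: 14 (Z)-3-chloro-2-(pent-3-yn-1-yl)prop-2-en-1-ol, via pent-3-yn-1-ylmagnesium bromide 12 (not isolated), via alkenylmagnesium alkoxide 13 (not isolated)
Conditions: 10 (2.4 equiv), Mg, THF, 20 °C; then 11, CuI (10 mol %), Et2O/THF, −10 to 35 °C; then NCS, −40 to 20 °C
Reagents that add atoms: N-chlorosuccinimide, O=C1CCC(=O)N1Cl
Why: Duboudin–Jousseaume Cu-catalysed anti-carbomagnesiation of the propargylic alkoxide puts the alkyl group on C2 and magnesium on C3 cis to CH2O in a five-membered chelate, and chlorination of the C–Mg bond with retention (as in the usual iodine quench) fixes the (Z)-chloroalkene that later becomes C2 cis to CH2OH.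

Step 8
Reactants: 14 (Z)-3-chloro-2-(pent-3-yn-1-yl)prop-2-en-1-ol
Product: 15 tert-butyl{[(Z)-3-chloro-2-(pent-3-yn-1-yl)prop-2-en-1-yl]oxy}dimethylsilane
Conditions: TBSCl, imidazole, DMF, 20 °C
Reagents that add atoms: tert-butyldimethylsilyl chloride, CC(C)(C)[Si](C)(C)Cl
Why: Standard silylation of the primary allylic alcohol, which must be masked for the Grignard step and for the later selective iodination.

Step 9
Reactants: 15 tert-butyl{[(Z)-3-chloro-2-(pent-3-yn-1-yl)prop-2-en-1-yl]oxy}dimethylsilane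
Product: 17 tert-butyl({(Z)-3-chloro-2-[(E)-4-iodopent-3-en-1-yl]prop-2-en-1-yl}oxy)dimethylsilane, via alkenylzirconocene chloride 16 (not isolated)
Conditions: Cp2Zr(H)Cl (1.5 equiv), THF, 45 °C; then I2, −20 °C
Reagents that add atoms: iodine, II
Why: Hydrozirconation is a syn addition that after equilibration places zirconium on the methyl-bearing carbon of a 2-alkyne (about 9:1), and iodinolysis with retention gives the (E)-2-iodoalkene; the trisubstituted chloroalkene is too hindered to react.

Step 10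
Reactants: 8 (Z)-1-bromo-6-iodo-3-methylhex-3-ene; 17 tert-butyl({(Z)-3-chloro-2-[(E)-4-iodopent-3-en-1-yl]prop-2-en-1-yl}oxy)dimethylsilane
Product: 19 tert-butyl{[(2Z,5E,9Z)-12-bromo-2-(chloromethylidene)-6,10-dimethyldodeca-5,9-dien-1-yl]oxy}dimethylsilane, via alkylzinc iodide 18 (not isolated)
Conditions: 8, Zn dust (Me3SiCl/BrCH2CH2Br-activated), THF, 35 °C; then 17 (0.8 equiv), PdCl2(dppf) (5 mol %), THF, 20–40 °C
Reagents that add atoms: none
Why: Zinc inserts into the primary C–I bond but not the C–Br bond, and Negishi coupling with the alkenyl iodide proceeds with retention of the (E)-geometry while the alkenyl chloride and alkyl bromide do not undergo oxidative addition under these conditions.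

Step 11
Reactants: 20 nerol
Product: 21 (2S,3R)-2,3-epoxynerol
Conditions: Ti(OiPr)4 (10 mol %), L-(+)-diethyl tartrate (12 mol %), t-BuOOH, 4 Å MS, CH2Cl2, −20 °C
Reagents that add atoms: tert-butyl hydroperoxide, CC(C)(C)OO
Why: Katsuki–Sharpless asymmetric epoxidation is directed by the allylic hydroxyl, so only the 2,3-olefin reacts, and the L-(+)-tartrate catalyst gives the (2S,3R)-epoxide (about 90% ee), which sets the carbinol stereocentre.

Step 12
Reactants: 19 tert-butyl{[(2Z,5E,9Z)-12-bromo-2-(chloromethylidene)-6,10-dimethyldodeca-5,9-dien-1-yl]oxy}dimethylsilane; 21 (2S,3R)-2,3-epoxynerol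
Product: 24 (2R,3R)-2-[(3Z,7E,11Z)-11-({[tert-butyl(dimethyl)silyl]oxy}methyl)-12-chloro-3,7-dimethyldodeca-3,7,11-trien-1-yl]-3,7-dimethyloct-6-ene-1,3-diol, via Grignard reagent 22 (not isolated), via lithium epoxynerolate 23 (not isolated)
Conditions: 19, Mg, THF, 25 °C; 21 (1.5 equiv), n-BuLi, THF, −78 °C; combine, CuI (15 mol %), −40 to 0 °C; aq NH4Cl
Reagents that add atoms: none
Why: Cu-catalysed Grignard opening of a 3,3-disubstituted 2,3-epoxy alkoxide is an SN2 attack at the less substituted C2 with inversion, which creates ring carbon C1 as (R) next to the untouched (R)-carbinol; the alkenyl chloride does not insert magnesium at this temperature.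

Step 13
Reactants: 24 the (2R,3R)-1,3-diol
Product: 25 (2S,3R)-2-[(3Z,7E,11Z)-11-({[tert-butyl(dimethyl)silyl]oxy}methyl)-12-chloro-3,7-dimethyldodeca-3,7,11-trien-1-yl]-1-iodo-3,7-dimethyloct-6-en-3-ol
Conditions: I2, PPh3, imidazole, CH2Cl2, 0 °C, dark
Reagents that add atoms: iodine, II
Why: Garegg–Samuelsson iodination is selective for the primary hydroxyl over the tertiary one (the descriptor at C2 changes to S only because CH2I outranks the carbinol carbon).

Step 14
Reactants: 25 the primary iodide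
Product: 28 (R)-2-[(1R,3Z,7E,11Z)-4-({[tert-butyl(dimethyl)silyl]oxy}methyl)-8,12-dimethylcyclotetradeca-3,7,11-trien-1-yl]-6-methylhept-5-en-2-ol, via alkyllithium alkoxide 26 (not isolated), via alkylzinc chloride 27 (not isolated)
Conditions: t-BuLi (3.1 equiv), Et2O, −78 °C; ZnCl2, THF, −78 to 20 °C; slow addition (12 h) to Pd[P(t-Bu)3]2 (10 mol %), THF/NMP, 60 °C, 2 mM; aq NH4Cl
Reagents that add atoms: none
Why: Proposed new method: iodine–lithium exchange outruns any reaction of t-BuLi with the alkenyl chloride, transmetalation gives a primary alkylzinc tethered to the (Z)-chloroalkene, and C–Cl oxidative addition at the electron-rich Pd–P(t-Bu)3 centre, transmetalation and reductive elimination close the 14-membered ring with retention of olefin geometry under high dilution; the closest known reactions are the intermolecular Negishi coupling of alkylzinc halides with alkenyl chlorides and B-alkyl Suzuki macrocyclisations.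

Step 15
Reactants: 28 the silyl-protected macrocycle
Product: 29 (R)-2-[(1R,3Z,7E,11Z)-4-(hydroxymethyl)-8,12-dimethylcyclotetradeca-3,7,11-trien-1-yl]-6-methylhept-5-en-2-ol
Conditions: Bu4NF, THF, 0 to 20 °C
Reagents that add atoms: none
Why: Fluoride-mediated desilylation cleaves the primary silyl ether and leaves the olefins and both stereocentres untouched.

**Compound list**
1 | 4-methylanisole | COc1ccc(C)cc1 | starting material
2 | 1-methoxy-4-methylcyclohexa-1,4-diene | COC1=CCC(C)=CC1 | intermediate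
3 | methyl (Z)-6-hydroperoxy-6-methoxy-4-methylhex-3-enoate (in situ) | COC(=O)C/C=C(/C)CC(OC)OO | intermediate
4 | methyl (Z)-4-methyl-6-oxohex-3-enoate (in situ) | COC(=O)C/C=C(/C)CC=O | intermediate
5 | methyl (Z)-6-hydroxy-4-methylhex-3-enoate | COC(=O)C/C=C(/C)CCO | intermediate
6 | methyl (Z)-6-bromo-4-methylhex-3-enoate | COC(=O)C/C=C(/C)CCBr | intermediate
7 | (Z)-6-bromo-4-methylhex-3-en-1-ol | OCC/C=C(/C)CCBr | intermediate
8 | (Z)-1-bromo-6-iodo-3-methylhex-3-ene | ICC/C=C(/C)CCBr | intermediate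
9 | pent-3-yn-1-ol | CC#CCCO | starting material
10 | 5-bromopent-2-yne | CC#CCCBr | intermediate
11 | prop-2-yn-1-ol | C#CCO | starting material
12 | pent-3-yn-1-ylmagnesium bromide (in situ) | CC#CCC[Mg]Br | intermediate
13 | bromomagnesium (Z)-3-(bromomagnesio)-2-(pent-3-yn-1-yl)prop-2-en-1-olate (in situ) | Br[Mg]/C=C(\CO[Mg]Br)CCC#CC | intermediate
14 | (Z)-3-chloro-2-(pent-3-yn-1-yl)prop-2-en-1-ol | Cl/C=C(\CO)CCC#CC | intermediate
15 | tert-butyl{[(Z)-3-chloro-2-(pent-3-yn-1-yl)prop-2-en-1-yl]oxy}dimethylsilane | Cl/C=C(\CO[Si](C)(C)C(C)(C)C)CCC#CC | intermediate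
16 | chloro{(2E,6Z)-7-chloro-6-[(tert-butyldimethylsilyloxy)methyl]hepta-2,6-dien-2-yl}bis(cyclopentadienyl)zirconium (in situ) | Cl/C=C(\CO[Si](C)(C)C(C)(C)C)CC/C=C(\C)[Zr](Cl)(C1C=CC=C1)C1C=CC=C1 | intermediate
17 | tert-butyl({(Z)-3-chloro-2-[(E)-4-iodopent-3-en-1-yl]prop-2-en-1-yl}oxy)dimethylsilane | Cl/C=C(\CO[Si](C)(C)C(C)(C)C)CC/C=C(\C)I | intermediate
18 | [(Z)-6-bromo-4-methylhex-3-en-1-yl]zinc iodide (in situ) | I[Zn]CC/C=C(/C)CCBr | intermediate
19 | tert-butyl{[(2Z,5E,9Z)-12-bromo-2-(chloromethylidene)-6,10-dimethyldodeca-5,9-dien-1-yl]oxy}dimethylsilane | Cl/C=C(\CO[Si](C)(C)C(C)(C)C)CC/C=C(\C)CC/C=C(/C)CCBr | intermediate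
20 | nerol, (Z)-3,7-dimethylocta-2,6-dien-1-ol | CC(C)=CCC/C(C)=C\CO | starting material
21 | (2S,3R)-2,3-epoxynerol, [(2S,3R)-3-methyl-3-(4-methylpent-3-en-1-yl)oxiran-2-yl]methanol | OC[C@@H]1O[C@]1(C)CCC=C(C)C | intermediate
22 | [(3Z,7E,11Z)-11-({[tert-butyl(dimethyl)silyl]oxy}methyl)-12-chloro-3,7-dimethyldodeca-3,7,11-trien-1-yl]magnesium bromide (in situ) | Cl/C=C(\CO[Si](C)(C)C(C)(C)C)CC/C=C(\C)CC/C=C(/C)CC[Mg]Br | intermediate
23 | lithium alkoxide of (2S,3R)-2,3-epoxynerol (in situ) | [Li]OC[C@@H]1O[C@]1(C)CCC=C(C)C | intermediate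
24 | (2R,3R)-2-[(3Z,7E,11Z)-11-({[tert-butyl(dimethyl)silyl]oxy}methyl)-12-chloro-3,7-dimethyldodeca-3,7,11-trien-1-yl]-3,7-dimethyloct-6-ene-1,3-diol | CC(C)=CCC[C@@](C)(O)[C@@H](CO)CC/C(C)=C\CC/C(C)=C/CC/C(CO[Si](C)(C)C(C)(C)C)=C/Cl | intermediate
25 | (2S,3R)-2-[(3Z,7E,11Z)-11-({[tert-butyl(dimethyl)silyl]oxy}methyl)-12-chloro-3,7-dimethyldodeca-3,7,11-trien-1-yl]-1-iodo-3,7-dimethyloct-6-en-3-ol | CC(C)=CCC[C@@](C)(O)[C@@H](CI)CC/C(C)=C\CC/C(C)=C/CC/C(CO[Si](C)(C)C(C)(C)C)=C/Cl | intermediate
26 | C2-lithio lithium alkoxide derived from 25 (in situ) | CC(C)=CCC[C@@](C)(O[Li])[C@@H](C[Li])CC/C(C)=C\CC/C(C)=C/CC/C(CO[Si](C)(C)C(C)(C)C)=C/Cl | intermediate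
27 | C2-chlorozincio lithium alkoxide derived from 25 (in situ) | CC(C)=CCC[C@@](C)(O[Li])[C@@H](C[Zn]Cl)CC/C(C)=C\CC/C(C)=C/CC/C(CO[Si](C)(C)C(C)(C)C)=C/Cl | intermediate
28 | (R)-2-[(1R,3Z,7E,11Z)-4-({[tert-butyl(dimethyl)silyl]oxy}methyl)-8,12-dimethylcyclotetradeca-3,7,11-trien-1-yl]-6-methylhept-5-en-2-ol | CC(C)=CCC[C@@](C)(O)[C@H]1C/C=C(\CO[Si](C)(C)C(C)(C)C)CC/C=C(\C)CC/C=C(/C)CC1 | intermediate
29 | (R)-2-[(1R,3Z,7E,11Z)-4-(hydroxymethyl)-8,12-dimethylcyclotetradeca-3,7,11-trien-1-yl]-6-methylhept-5-en-2-ol | CC(C)=CCC[C@@](C)(O)[C@H]1C/C=C(\CO)CC/C=C(\C)CC/C=C(/C)CC1 | target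

**Count**
Total steps: 15. Longest linear sequence: 10 steps (steps 1, 2, 3, 4, 5, 10, 12, 13, 14, 15, from 4-methylanisole).

**Three steps most likely to fail, with fallbacks**

Step 14 (highest risk: a macrocyclic alkyl–alkenyl coupling onto an alkenyl chloride has no direct precedent). The fallback sets out from 25 and returns at 28. Iodine–lithium exchange on 25 (t-BuLi, Et2O, −78 °C) followed by capture with 9-methoxy-9-borabicyclo[3.3.1]nonane gives the lithium alkyl(methoxy)borinate F1. F1 is then cyclised as a B-alkyl Suzuki–Miyaura macrocyclisation (Pd(OAc)2, SPhos, aq K3PO4, THF/DMF, 60 °C, high dilution) to give 28. This swaps the moisture-sensitive organozinc for a boron "ate" complex, the reaction class with established macrocyclisation precedent.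

Step 12 (a valuable, functionalised Grignard reagent must open a trisubstituted epoxy alcohol and cannot be used in excess). The fallback sets out from 7 and returns at 24, and it changes the order of fragment union so that a cheap, simple Grignard reagent is used in excess. Alcohol 7 is converted (PPh3, CCl4) into (Z)-1-bromo-6-chloro-3-methylhex-3-ene F2. Magnesium inserts only into its C–Br bond to give [(Z)-6-chloro-3-methylhex-3-en-1-yl]magnesium bromide F3, which (3 equiv, CuI) opens lithium epoxynerolate 23 to give the chloro diol F4. Halide exchange (NaI, acetone, reflux) gives the iodo diol F5. Treatment with t-BuLi (4.1 equiv) and then ZnCl2 gives the organozinc dialkoxide F6, which undergoes the PdCl2(dppf)-catalysed Negishi coupling with alkenyl iodide 17 to give 24.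

Step 7 (carbomagnesiation with a Grignard reagent bearing β-hydrogens, and a chlorine rather than the usual iodine quench). The fallback sets out from 10 and 11 and returns at 14. The carbomagnesiation is run with the well-precedented iodine quench to give (Z)-3-iodo-2-(pent-3-yn-1-yl)prop-2-en-1-ol F7. The iodine is then exchanged for chlorine with retention of geometry (CuCl, DMF, 110 °C) to give 14.

**Further compounds**
F1 | step 14 | lithium alkyl(methoxy)borinate of 9-borabicyclo[3.3.1]nonane derived from 25 (lithium alkoxide) | CC(C)=CCC[C@@](C)(O[Li])[C@@H](C[B-]1(OC)C2CCCC1CCC2)CC/C(C)=C\CC/C(C)=C/CC/C(CO[Si](C)(C)C(C)(C)C)=C/Cl.[Li+]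
F2 | step 12 | (Z)-1-bromo-6-chloro-3-methylhex-3-ene | ClCC/C=C(/C)CCBr
F3 | step 12 | [(Z)-6-chloro-3-methylhex-3-en-1-yl]magnesium bromide | ClCC/C=C(/C)CC[Mg]Br
F4 | step 12 | (2R,3R)-2-[(Z)-6-chloro-3-methylhex-3-en-1-yl]-3,7-dimethyloct-6-ene-1,3-diol | CC(C)=CCC[C@@](C)(O)[C@@H](CO)CC/C(C)=C\CCCl
F5 | step 12 | (2R,3R)-2-[(Z)-6-iodo-3-methylhex-3-en-1-yl]-3,7-dimethyloct-6-ene-1,3-diol | CC(C)=CCC[C@@](C)(O)[C@@H](CO)CC/C(C)=C\CCI
F6 | step 12 | chlorozinc reagent of F5 as its dilithium dialkoxide | CC(C)=CCC[C@@](C)(O[Li])[C@@H](CO[Li])CC/C(C)=C\CC[Zn]Cl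
F7 | step 7 | (Z)-3-iodo-2-(pent-3-yn-1-yl)prop-2-en-1-ol | I/C=C(\CO)CCC#CC
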